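**Retrosynthetic overview**

1. Eremophilane numbering is used (ring A = C1–C5 and C10, ring B = C5–C10, methyl C14 on C5, methyl C15 on C4). The last cuts are the angelate on the side-chain primary oxygen and then the C3–O acyl bond, which leaves the C3 alcohol and a (Z)-4-silyloxy-2-methylbut-2-enoic acid taken from 3-methylfuran-2(5H)-one.
2. The C7 isopropylidene is cut by retro-aldol condensation to acetone and a 6-en-8-one, which is the allylic oxidation product of a 6-ene-8,9-diol.
3. Enabling feature: in ring B, C7 is sp2 and the neighbours C8 (C=O) and C9 (CHOH) both carry oxygen, while the C1–C4 chain of ring A joins C10 to C5. Ring B is therefore the [4+2] adduct of a C5=C6–C7=C8 diene and a C9=C10 alkene, with both oxygens carried as C–B bonds.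
4. Key disconnection (C8–C9 and C5–C10 in one operation): an acyclic (E,E)-dienylboronate bearing a terminal alkyne. Alkyne hydroboration creates the vinylborane dienophile, the intramolecular Diels–Alder reaction closes ring B and, through the tether, ring A in the same event (no ring exists before it), and oxidation gives the 8,9-diol.
5. The open chain comes from a syn aldol (C3, C4), an aldehyde-to-alkyne homologation, carboalumination–iodination (C14 methyl, E-C5=C6) and a Heck reaction with vinyl-B(pin) (C7, C8).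

Key step: step 9

Remark: α denotes the face of the decalin opposite to the C5 methyl group (both methyl groups are β). It is assumed that the chair-like C1–C4 tether places the C3 silyloxy and C4 methyl groups equatorial in the cycloaddition, as in related substituted 1,7,9-decatrienes.

**Route**

Step 1
Reactants: 1 5-(trimethylsilyl)pent-4-yn-1-ol
Product: 2 5-(trimethylsilyl)pent-4-ynal
Conditions: PhI(OAc)2, TEMPO (10 mol %), CH2Cl2, rt
Reagents that add atoms: none
Why: Oxoammonium (TEMPO) oxidation takes the primary alcohol to the aldehyde without over-oxidation and leaves the C-silylated alkyne untouched.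

Step 2
Reactants: 2 5-(trimethylsilyl)pent-4-ynal; 3 (S)-4-benzyl-3-propanoyl-1,3-thiazolidine-2-thione
Product: 5 (S)-4-benzyl-3-[(2S,3R)-3-hydroxy-2-methyl-7-(trimethylsilyl)hept-6-ynoyl]-1,3-thiazolidine-2-thione, via chlorotitanium enolate 4 (not isolated)
Conditions: TiCl4, i-Pr2NEt, N-methylpyrrolidinone, CH2Cl2, 0 °C; then 2, 0 °C
Reagents that add atoms: none
Why: Crimmins titanium aldol in its Evans-syn mode: the Z-enolate reacts through a non-chelated chair Zimmerman–Traxler transition state on the face away from the benzyl group, which should set the future C3 and C4 as the 2S,3R syn pair.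

Step 3
Reactants: 5 (S)-4-benzyl-3-[(2S,3R)-3-hydroxy-2-methyl-7-(trimethylsilyl)hept-6-ynoyl]-1,3-thiazolidine-2-thione
Product: 6 (S)-4-benzyl-3-[(2S,3R)-2-methyl-3-(triethylsilyloxy)-7-(trimethylsilyl)hept-6-ynoyl]-1,3-thiazolidine-2-thione
Conditions: Et3SiOTf, 2,6-lutidine, CH2Cl2, −78 to 0 °C
Reagents that add atoms: triethylsilyl trifluoromethanesulfonate CC[Si](CC)(CC)OS(=O)(=O)C(F)(F)F
Why: Standard silylation of the aldol hydroxyl; the triethylsilyl ether is chosen because it can later be removed in the presence of a tert-butyldimethylsilyl ether.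

Step 4
Reactants: 6 (S)-4-benzyl-3-[(2S,3R)-2-methyl-3-(triethylsilyloxy)-7-(trimethylsilyl)hept-6-ynoyl]-1,3-thiazolidine-2-thione
Product: 7 (2S,3R)-2-methyl-3-(triethylsilyloxy)-7-(trimethylsilyl)hept-6-ynal
Conditions: i-Bu2AlH, CH2Cl2, −78 °C; Rochelle salt work-up
Reagents that add atoms: none
Why: N-acyl thiazolidinethiones are reduced directly to aldehydes because the tetrahedral aluminate is stable at −78 °C, so the auxiliary is released without epimerisation of the α-methyl centre.

Step 5
Reactants: 7 (2S,3R)-2-methyl-3-(triethylsilyloxy)-7-(trimethylsilyl)hept-6-ynal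
Product: 8 (3R,4R)-3-methyl-4-(triethylsilyloxy)-8-(trimethylsilyl)octa-1,7-diyne
Conditions: Me3SiCHN2, n-BuLi, THF, −78 °C; then 7, −78 to 0 °C
Reagents that add atoms: (trimethylsilyl)diazomethane C[Si](C)(C)C=[N+]=[N-]
Why: Colvin homologation (addition of the lithiated diazo compound, loss of silanolate, 1,2-hydrogen shift of the alkylidene carbene) gives the terminal alkyne under aprotic low-temperature conditions that keep both the C-silyl alkyne and the α-stereocentre intact.

Step 6
Reactants: 8 (3R,4R)-3-methyl-4-(triethylsilyloxy)-8-(trimethylsilyl)octa-1,7-diyne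
Product: 10 (1E,3R,4R)-1-iodo-2,3-dimethyl-4-(triethylsilyloxy)-8-(trimethylsilyl)oct-1-en-7-yne, via alkenylalane 9 (not isolated)
Conditions: Me3Al, Cp2ZrCl2 (25 mol %), H2O (1.5 equiv), CH2Cl2, −30 °C; then I2, THF, −30 to 0 °C
Reagents that add atoms: trimethylaluminium C[Al](C)C; iodine II
Why: Zirconium-catalysed Negishi carboalumination adds methyl and aluminium syn across the terminal alkyne with methyl on the internal carbon, and iodinolysis with retention should give the E-iodide in which C4 is trans to iodine, while the silyl-capped alkyne does not react.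

Step 7
Reactants: 10 (1E,3R,4R)-1-iodo-2,3-dimethyl-4-(triethylsilyloxy)-8-(trimethylsilyl)oct-1-en-7-yne; 11 vinylboronic acid pinacol ester
Product: 12 2-[(1E,3E,5R,6R)-4,5-dimethyl-6-(triethylsilyloxy)-10-(trimethylsilyl)deca-1,3-dien-9-yn-1-yl]-4,4,5,5-tetramethyl-1,3,2-dioxaborolane
Conditions: Pd(OAc)2 (5 mol %), P(o-tol)3, AgOAc, MeCN, 50 °C
Reagents that add atoms: none
Why: Heck–Mizoroki reaction: the alkenylpalladium iodide inserts the vinylboronate at its terminal carbon and syn β-hydride elimination should give the 1E,3E-dienylboronate with retention of the C5=C6 geometry, the base-free silver conditions disfavouring Suzuki–Miyaura transmetalation.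

Step 8
Reactants: 12 2-[(1E,3E,5R,6R)-4,5-dimethyl-6-(triethylsilyloxy)-10-(trimethylsilyl)deca-1,3-dien-9-yn-1-yl]-4,4,5,5-tetramethyl-1,3,2-dioxaborolane
Product: 13 2-[(1E,3E,5R,6R)-4,5-dimethyl-6-(triethylsilyloxy)deca-1,3-dien-9-yn-1-yl]-4,4,5,5-tetramethyl-1,3,2-dioxaborolane
Conditions: K2CO3 (cat.), MeOH/THF, 0 °C to rt
Reagents that add atoms: none
Why: Methoxide-catalysed protodesilylation cleaves only the C(sp)–Si bond; the pinacol boronate and the secondary triethylsilyl ether are expected to survive.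

Step 9
Reactants: 13 2-[(1E,3E,5R,6R)-4,5-dimethyl-6-(triethylsilyloxy)deca-1,3-dien-9-yn-1-yl]-4,4,5,5-tetramethyl-1,3,2-dioxaborolane
Product: 16 3α-(triethylsilyloxy)-10αH-eremophil-6-ene-8α,9α-diol, via trienylborane 14 (not isolated), via diboryl cycloadduct 15 (not isolated)
Conditions: Cy2BH (1.05 equiv; from BH3·SMe2 and cyclohexene), THF, 0 °C to rt; then toluene (0.005 M), 70 °C; then NaOH, H2O2, THF/H2O, 0 °C to rt
Reagents that add atoms: hydrogen peroxide OO
Why: Cy2BH adds syn and anti-Markovnikov to the terminal alkyne (faster than to the dienylboronate) and gives the (E)-alkenylborane 14 with boron on C9, whose empty p orbital lowers the LUMO of C9=C10. 14 should then undergo a type 1 intramolecular Diels–Alder reaction of the 1,7,9-decatriene kind (diene C5=C6–C7=C8, dienophile C9=C10); the closest known reaction types are [4+2] cycloadditions of B-alkenyl dialkylboranes, inter- and intramolecular, and of 1-boryl-1,3-dienes. Ring B closes by the concerted suprafacial [4+2] cycloaddition that makes C8–C9 and C5–C10, and ring A closes in the same event as the six-membered tether ring through the C5–C10 bond. C9 is set relative to C10 by the E geometry of the alkenylborane (boron cis to H-10), C8 relative to C5 by the E,E diene, the trans ring fusion (C14 methyl β, H-10 α) by the boron-endo transition state of an E dienophile with a terminal activator, and the absolute sense at C5 and C10 by the chair-like tether that keeps the C3 silyloxy and C4 methyl groups equatorial. Alkaline peroxide then replaces both C–B bonds by C–O bonds with retention, which gives the 8α,9α-diol. The step needs chemoselective monohydroboration (one equivalent of a bulky dialkylborane at 0 °C), endo selectivity (secondary interaction of boron with the diene) and no 1,3-shift of the allylic boron on C8 (secured by its being a pinacol ester and not a dialkylborane).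

Step 10
Reactants: 16 3α-(triethylsilyloxy)-10αH-eremophil-6-ene-8α,9α-diol
Product: 17 9α-hydroxy-3α-(triethylsilyloxy)-10αH-eremophil-6-en-8-one
Conditions: MnO2 (activated, excess), CH2Cl2, rt
Reagents that add atoms: none
Why: MnO2 oxidises the allylic C8 carbinol selectively and should leave the saturated secondary C9 hydroxyl alone.

Step 11
Reactants: 17 9α-hydroxy-3α-(triethylsilyloxy)-10αH-eremophil-6-en-8-one
Product: 18 9α-(tert-butyldimethylsilyloxy)-3α-(triethylsilyloxy)-10αH-eremophil-6-en-8-one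
Conditions: t-BuMe2SiOTf, 2,6-lutidine, CH2Cl2, −78 to 0 °C
Reagents that add atoms: tert-butyldimethylsilyl trifluoromethanesulfonate CC(C)(C)[Si](C)(C)OS(=O)(=O)C(F)(F)F
Why: Silyl triflate silylation of the hindered α-ketol hydroxyl masks C9–OH for the enolate chemistry and the later esterification at C3.

Step 12
Reactants: 18 9α-(tert-butyldimethylsilyloxy)-3α-(triethylsilyloxy)-10αH-eremophil-6-en-8-one; 19 acetone
Product: 21 9α-(tert-butyldimethylsilyloxy)-11-hydroxy-3α-(triethylsilyloxy)-10αH-eremophilan-8-one, via lithium enolate 20 (not isolated)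
Conditions: LiBH(s-Bu)3, THF, −78 °C; then 19, −78 °C; AcOH quench at −78 °C
Reagents that add atoms: none
Why: Conjugate hydride addition to the β-unsubstituted cyclohexenone gives the regiodefined C7 lithium enolate, which adds to acetone (reductive aldol); the C7 configuration is not controlled and does not matter because it is removed in step 13.

Step 13
Reactants: 21 9α-(tert-butyldimethylsilyloxy)-11-hydroxy-3α-(triethylsilyloxy)-10αH-eremophilan-8-one
Product: 23 9α-(tert-butyldimethylsilyloxy)-3α-(triethylsilyloxy)-10αH-eremophil-7(11)-en-8-one, via tertiary mesylate 22 (not isolated)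
Conditions: MsCl, Et3N, CH2Cl2, 0 °C; then DBU, rt to 40 °C
Reagents that add atoms: none
Why: Mesylation of the tertiary alcohol and base-induced elimination through the C7 enolate (E1cB) should give the conjugated tetrasubstituted C7=C11 alkene, any isopropenyl isomer being drawn into conjugation by DBU, while C9 stays in its stable equatorial configuration.

Step 14
Reactants: 23 9α-(tert-butyldimethylsilyloxy)-3α-(triethylsilyloxy)-10αH-eremophil-7(11)-en-8-one
Product: 24 9α-(tert-butyldimethylsilyloxy)-3α-hydroxy-10αH-eremophil-7(11)-en-8-one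
Conditions: pyridinium p-toluenesulfonate, MeOH/CH2Cl2, 0 °C to rt
Reagents that add atoms: none
Why: Acid-catalysed methanolysis cleaves a triethylsilyl ether far faster than a tert-butyldimethylsilyl ether, so only the C3 hydroxyl should be freed.

Step 15
Reactants: 25 3-methylfuran-2(5H)-one
Product: 28 (Z)-4-(tert-butyldimethylsilyloxy)-2-methylbut-2-enoic acid, via lithium carboxylate 26 (not isolated), via bis-silyl derivative 27 (not isolated)
Conditions: LiOH, THF/H2O, rt; concentrate and dry; t-BuMe2SiCl, imidazole, DMF, rt; then aq. citric acid (pH 4–5), THF, 0 °C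
Reagents that add atoms: lithium hydroxide [Li+].[OH-]; tert-butyldimethylsilyl chloride CC(C)(C)[Si](C)(C)Cl
Why: Saponification opens the butenolide with the Z geometry fixed by the ring, silylation caps the hydroxyl before it can relactonise, and the labile silyl ester is hydrolysed selectively on mild acidic work-up.

Step 16
Reactants: 24 9α-(tert-butyldimethylsilyloxy)-3α-hydroxy-10αH-eremophil-7(11)-en-8-one; 28 (Z)-4-(tert-butyldimethylsilyloxy)-2-methylbut-2-enoic acid
Product: 30 9α-(tert-butyldimethylsilyloxy)-8-oxo-10αH-eremophil-7(11)-en-3α-yl (Z)-4-(tert-butyldimethylsilyloxy)-2-methylbut-2-enoate, via mixed anhydride 29 (not isolated)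
Conditions: 28, 2,4,6-trichlorobenzoyl chloride, Et3N, toluene, rt; then 24, toluene, 80 °C
Reagents that add atoms: none
Why: Yamaguchi-type mixed-anhydride esterification run without DMAP, as used for angelates of hindered alcohols, should acylate the equatorial C3 hydroxyl without Z-to-E isomerisation of the acid, the C9 oxygen being blocked as its silyl ether.

Step 17
Reactants: 30 9α-(tert-butyldimethylsilyloxy)-8-oxo-10αH-eremophil-7(11)-en-3α-yl (Z)-4-(tert-butyldimethylsilyloxy)-2-methylbut-2-enoate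
Product: 31 9α-hydroxy-8-oxo-10αH-eremophil-7(11)-en-3α-yl (Z)-4-hydroxy-2-methylbut-2-enoate
Conditions: HF·pyridine, pyridine, THF, 0 °C to rt
Reagents that add atoms: none
Why: Buffered fluoride cleaves both Si–O bonds and should spare the ester and the enone, and the absence of base keeps the Z-γ-hydroxy enoate from lactonising.

Step 18
Reactants: 31 9α-hydroxy-8-oxo-10αH-eremophil-7(11)-en-3α-yl (Z)-4-hydroxy-2-methylbut-2-enoate; 32 angelic acid
Product: 34 9α-hydroxy-8-oxo-10αH-eremophil-7(11)-en-3α-yl (Z)-2-methyl-4-[(Z)-2-methylbut-2-enoyloxy]but-2-enoate, via angelic mixed anhydride 33 (not isolated)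
Conditions: 32, 2,4,6-trichlorobenzoyl chloride, Et3N, toluene, rt; then crude 31 (1.2 equiv of anhydride), toluene, 60 °C
Reagents that add atoms: none
Why: The mixed anhydride of angelic acid should acylate the primary allylic hydroxyl in preference to the hindered, hydrogen-bonded C9 hydroxyl, and the DMAP-free conditions avoid isomerisation of the angelate to the tiglate.

**Compound list**

1 | 5-(trimethylsilyl)pent-4-yn-1-ol | C[Si](C)(C)C#CCCCO | starting material
2 | 5-(trimethylsilyl)pent-4-ynal | C[Si](C)(C)C#CCCC=O | intermediate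
3 | (S)-4-benzyl-3-propanoyl-1,3-thiazolidine-2-thione | CCC(=O)N1[C@@H](Cc2ccccc2)CSC1=S | starting material
4 | trichlorotitanium (Z)-enolate of 3 (not isolated) | C/C=C(\O[Ti](Cl)(Cl)Cl)N1[C@@H](Cc2ccccc2)CSC1=S | intermediate
5 | (S)-4-benzyl-3-[(2S,3R)-3-hydroxy-2-methyl-7-(trimethylsilyl)hept-6-ynoyl]-1,3-thiazolidine-2-thione | O[C@H](CCC#C[Si](C)(C)C)[C@@H](C(=O)N1[C@@H](Cc2ccccc2)CSC1=S)C | intermediate
6 | (S)-4-benzyl-3-[(2S,3R)-2-methyl-3-(triethylsilyloxy)-7-(trimethylsilyl)hept-6-ynoyl]-1,3-thiazolidine-2-thione | CC[Si](CC)(CC)O[C@H](CCC#C[Si](C)(C)C)[C@@H](C(=O)N1[C@@H](Cc2ccccc2)CSC1=S)C | intermediate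
7 | (2S,3R)-2-methyl-3-(triethylsilyloxy)-7-(trimethylsilyl)hept-6-ynal | CC[Si](CC)(CC)O[C@H](CCC#C[Si](C)(C)C)[C@@H](C=O)C | intermediate
8 | (3R,4R)-3-methyl-4-(triethylsilyloxy)-8-(trimethylsilyl)octa-1,7-diyne | CC[Si](CC)(CC)O[C@H](CCC#C[Si](C)(C)C)[C@@H](C#C)C | intermediate
9 | dimethyl[(1E,3R,4R)-2,3-dimethyl-4-(triethylsilyloxy)-8-(trimethylsilyl)oct-1-en-7-yn-1-yl]alane (not isolated) | CC[Si](CC)(CC)O[C@H](CCC#C[Si](C)(C)C)[C@@H](/C(C)=C/[Al](C)C)C | intermediate
10 | (1E,3R,4R)-1-iodo-2,3-dimethyl-4-(triethylsilyloxy)-8-(trimethylsilyl)oct-1-en-7-yne | CC[Si](CC)(CC)O[C@H](CCC#C[Si](C)(C)C)[C@@H](/C(C)=C/I)C | intermediate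
11 | vinylboronic acid pinacol ester (4,4,5,5-tetramethyl-2-vinyl-1,3,2-dioxaborolane) | C=CB1OC(C)(C)C(C)(C)O1 | starting material
12 | 2-[(1E,3E,5R,6R)-4,5-dimethyl-6-(triethylsilyloxy)-10-(trimethylsilyl)deca-1,3-dien-9-yn-1-yl]-4,4,5,5-tetramethyl-1,3,2-dioxaborolane | CC[Si](CC)(CC)O[C@H](CCC#C[Si](C)(C)C)[C@@H](/C(C)=C/C=C/B1OC(C)(C)C(C)(C)O1)C | intermediate
13 | 2-[(1E,3E,5R,6R)-4,5-dimethyl-6-(triethylsilyloxy)deca-1,3-dien-9-yn-1-yl]-4,4,5,5-tetramethyl-1,3,2-dioxaborolane | CC[Si](CC)(CC)O[C@H](CCC#C)[C@@H](/C(C)=C/C=C/B1OC(C)(C)C(C)(C)O1)C | intermediate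
14 | dicyclohexyl[(1E,5R,6R,7E,9E)-6,7-dimethyl-10-(4,4,5,5-tetramethyl-1,3,2-dioxaborolan-2-yl)-5-(triethylsilyloxy)deca-1,7,9-trien-1-yl]borane (not isolated) | CC[Si](CC)(CC)O[C@H](CC/C=C/B(C1CCCCC1)C1CCCCC1)[C@@H](/C(C)=C/C=C/B1OC(C)(C)C(C)(C)O1)C | intermediate
15 | 9α-(dicyclohexylboryl)-8α-(4,4,5,5-tetramethyl-1,3,2-dioxaborolan-2-yl)-3α-(triethylsilyloxy)-10αH-eremophil-6-ene (not isolated) | CC[Si](CC)(CC)O[C@@H]1CC[C@H]2[C@H](B(C3CCCCC3)C3CCCCC3)[C@H](B3OC(C)(C)C(C)(C)O3)C=C[C@]2(C)[C@H]1C | intermediate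
16 | 3α-(triethylsilyloxy)-10αH-eremophil-6-ene-8α,9α-diol (trans-decalin, both methyls β) | CC[Si](CC)(CC)O[C@@H]1CC[C@H]2[C@H](O)[C@H](O)C=C[C@]2(C)[C@H]1C | intermediate
17 | 9α-hydroxy-3α-(triethylsilyloxy)-10αH-eremophil-6-en-8-one | CC[Si](CC)(CC)O[C@@H]1CC[C@H]2[C@H](O)C(=O)C=C[C@]2(C)[C@H]1C | intermediate
18 | 9α-(tert-butyldimethylsilyloxy)-3α-(triethylsilyloxy)-10αH-eremophil-6-en-8-one | CC[Si](CC)(CC)O[C@@H]1CC[C@H]2[C@H](O[Si](C)(C)C(C)(C)C)C(=O)C=C[C@]2(C)[C@H]1C | intermediate
19 | acetone | CC(C)=O | starting material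
20 | lithium 7-en-8-olate of 9α-(tert-butyldimethylsilyloxy)-3α-(triethylsilyloxy)-10αH-eremophilan-8-one (not isolated) | CC[Si](CC)(CC)O[C@@H]1CC[C@H]2[C@H](O[Si](C)(C)C(C)(C)C)C(O[Li])=CC[C@]2(C)[C@H]1C | intermediate
21 | 9α-(tert-butyldimethylsilyloxy)-11-hydroxy-3α-(triethylsilyloxy)-10αH-eremophilan-8-one (C7 epimers) | CC[Si](CC)(CC)O[C@@H]1CC[C@H]2[C@H](O[Si](C)(C)C(C)(C)C)C(=O)C(C(C)(C)O)C[C@]2(C)[C@H]1C | intermediate
22 | 11-methanesulfonate of 21 (not isolated) | CC[Si](CC)(CC)O[C@@H]1CC[C@H]2[C@H](O[Si](C)(C)C(C)(C)C)C(=O)C(C(C)(C)OS(C)(=O)=O)C[C@]2(C)[C@H]1C | intermediate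
23 | 9α-(tert-butyldimethylsilyloxy)-3α-(triethylsilyloxy)-10αH-eremophil-7(11)-en-8-one | CC[Si](CC)(CC)O[C@@H]1CC[C@H]2[C@H](O[Si](C)(C)C(C)(C)C)C(=O)C(=C(C)C)C[C@]2(C)[C@H]1C | intermediate
24 | 9α-(tert-butyldimethylsilyloxy)-3α-hydroxy-10αH-eremophil-7(11)-en-8-one | O[C@@H]1CC[C@H]2[C@H](O[Si](C)(C)C(C)(C)C)C(=O)C(=C(C)C)C[C@]2(C)[C@H]1C | intermediate
25 | 3-methylfuran-2(5H)-one | CC1=CCOC1=O | starting material
26 | lithium (Z)-4-hydroxy-2-methylbut-2-enoate (not isolated) | OC/C=C(/C)C(=O)[O-].[Li+] | intermediate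
27 | tert-butyldimethylsilyl (Z)-4-(tert-butyldimethylsilyloxy)-2-methylbut-2-enoate (not isolated) | CC(C)(C)[Si](C)(C)OC/C=C(/C)C(=O)O[Si](C)(C)C(C)(C)C | intermediate
28 | (Z)-4-(tert-butyldimethylsilyloxy)-2-methylbut-2-enoic acid | CC(C)(C)[Si](C)(C)OC/C=C(/C)C(=O)O | intermediate
29 | (Z)-4-(tert-butyldimethylsilyloxy)-2-methylbut-2-enoic 2,4,6-trichlorobenzoic anhydride (not isolated) | CC(C)(C)[Si](C)(C)OC/C=C(/C)C(=O)OC(=O)c1c(Cl)cc(Cl)cc1Cl | intermediate
30 | 9α-(tert-butyldimethylsilyloxy)-8-oxo-10αH-eremophil-7(11)-en-3α-yl (Z)-4-(tert-butyldimethylsilyloxy)-2-methylbut-2-enoate | CC(C)(C)[Si](C)(C)OC/C=C(/C)C(=O)O[C@@H]1CC[C@H]2[C@H](O[Si](C)(C)C(C)(C)C)C(=O)C(=C(C)C)C[C@]2(C)[C@H]1C | intermediate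
31 | 9α-hydroxy-8-oxo-10αH-eremophil-7(11)-en-3α-yl (Z)-4-hydroxy-2-methylbut-2-enoate | OC/C=C(/C)C(=O)O[C@@H]1CC[C@H]2[C@H](O)C(=O)C(=C(C)C)C[C@]2(C)[C@H]1C | intermediate
32 | angelic acid ((Z)-2-methylbut-2-enoic acid) | C/C=C(/C)C(=O)O | starting material
33 | (Z)-2-methylbut-2-enoic 2,4,6-trichlorobenzoic anhydride (not isolated) | C/C=C(/C)C(=O)OC(=O)c1c(Cl)cc(Cl)cc1Cl | intermediate
34 | (3R,4R,5R,9S,10R)-9-hydroxy-8-oxoeremophil-7(11)-en-3-yl (Z)-2-methyl-4-[(Z)-2-methylbut-2-enoyloxy]but-2-enoate (CNP0308665.1) | C/C=C(/C)C(=O)OC/C=C(/C)C(=O)O[C@@H]1CC[C@H]2[C@H](O)C(=O)C(=C(C)C)C[C@]2(C)[C@H]1C | target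

**Step count and risks**

Total step count: 18. Longest linear sequence: 17 steps (steps 1 to 14 and 16 to 18, from 1); step 15 is a one-step branch.

Steps most likely to fail:

Step 9. The cycloaddition may be too slow, because the C14 methyl is an inside substituent of the s-cis diene, so that the dialkylborane decomposes or reacts between molecules before it cyclises; the boron-endo preference may also be too weak and give cis-fused material. The fallback sets out from 13: Cp2ZrHCl-catalysed hydroboration with pinacolborane should give the isolable bis(pinacolboronate) triene F1. Its purely thermal intramolecular Diels–Alder reaction (toluene, 150 °C, sealed tube, BHT, or 12 kbar in CH2Cl2 at rt) should give the diboronate cycloadduct F2, whose ring-fusion isomers can be separated by chromatography. Oxidation with NaBO3·4H2O in THF/H2O comes back to the route at 16.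

Step 12. Hydride may add to the carbonyl carbon instead of C6, which is neopentyl (next to the quaternary C5), or the lithium aldolate may revert to enolate and acetone before the quench. The fallback sets out from 18: hydrogenation (H2, Pd/C, EtOAc) should give the saturated ketone F3. Kinetic deprotonation at the C7 methylene with LiN(i-Pr)2 (THF, −78 °C), transmetalation with ZnCl2 and addition of acetone come back to the route at 21.

Step 7. Transmetalation of the boronate to palladium (the Suzuki–Miyaura pathway) may compete with insertion, and insertion at the boron-bearing carbon would erode the regiocontrol. The fallback sets out from 10: iodine–lithium exchange (t-BuLi, Et2O, −78 °C) and formylation with DMF should give the (E)-enal F4. Boron-Wittig olefination with bis(4,4,5,5-tetramethyl-1,3,2-dioxaborolan-2-yl)methane and lithium 2,2,6,6-tetramethylpiperidide (THF, −78 °C to rt) should give the trans-alkenylboronate and comes back to the route at 12.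

**Further compounds**

F1 | step 9 | 2,2'-[(1E,5R,6R,7E,9E)-6,7-dimethyl-5-(triethylsilyloxy)deca-1,7,9-triene-1,10-diyl]bis(4,4,5,5-tetramethyl-1,3,2-dioxaborolane) | CC[Si](CC)(CC)O[C@H](CC/C=C/B1OC(C)(C)C(C)(C)O1)[C@@H](/C(C)=C/C=C/B1OC(C)(C)C(C)(C)O1)C
F2 | step 9 | 8α,9α-bis(4,4,5,5-tetramethyl-1,3,2-dioxaborolan-2-yl)-3α-(triethylsilyloxy)-10αH-eremophil-6-ene | CC[Si](CC)(CC)O[C@@H]1CC[C@H]2[C@H](B3OC(C)(C)C(C)(C)O3)[C@H](B3OC(C)(C)C(C)(C)O3)C=C[C@]2(C)[C@H]1C
F3 | step 12 | 9α-(tert-butyldimethylsilyloxy)-3α-(triethylsilyloxy)-10αH-eremophilan-8-one | CC[Si](CC)(CC)O[C@@H]1CC[C@H]2[C@H](O[Si](C)(C)C(C)(C)C)C(=O)CC[C@]2(C)[C@H]1C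
F4 | step 7 | (2E,4R,5R)-3,4-dimethyl-5-(triethylsilyloxy)-9-(trimethylsilyl)non-2-en-8-ynal | CC[Si](CC)(CC)O[C@H](CCC#C[Si](C)(C)C)[C@@H](/C(C)=C/C=O)C
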